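**Plan**

Retrosynthesis: the N1–C2 bond of the indoxyl ring is cut first, as a C–H/N–H dehydrogenative coupling read backwards. This opens the target to 1-(2-aminophenyl)-2,2-di(indol-3-yl)ethanone. NH2 then goes back to NO2, both C2–C3' bonds are cut to 2-nitrophenylglyoxal plus two indoles, and the glyoxal goes back to 2'-nitroacetophenone.
Forward: CH3 is oxidised to CHO and both indole rings are joined to that carbon in one double Friedel–Crafts operation. The nitro group, which keeps nitrogen away from the aldehyde, is then reduced, and the only ring to be built (N1–C2–C3–C3a–C7a) arises last.
Enabling feature: the future C2 is a methine alpha to the C3 ketone, so it enolises. It bears two indol-3-yl rings whose pyrrole nitrogens can carry its positive charge as a 3-alkylidene-3H-indole, and the NH2 group sits ortho on the benzoyl ring at five-membered-ring distance.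
A mediated two-electron anodic oxidation therefore turns C2 from nucleophile into electrophile within reach of N1. It sets the last bond of the fully substituted carbon with H2 as the only by-product and without any N-protecting group.
Stereochemistry: none to set, because C2 carries two identical indol-3-yl groups and the target is achiral.

Key step: step 4

Remark: the keto aldehyde made in step 1 equilibrates with its hydrate in wet solvents. It is drawn and counted as the free keto aldehyde, and either form serves in step 2.

**Step 1**
Reactants: 1 2'-nitroacetophenone
Product: 2 2-nitrophenylglyoxal [2-(2-nitrophenyl)-2-oxoacetaldehyde]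
Conditions: SeO2 (1.1 equiv), 1,4-dioxane/H2O, reflux; filtration through Celite, toluene azeotrope
Reagents that add atoms: selenium dioxide, O=[Se]=O
Why: Riley oxidation, in which SeO2 attacks the enol of the only enolisable position (the methyl ketone) and, after loss of elemental selenium and water, delivers the alpha-keto aldehyde while the nitroarene is inert to the oxidant.

**Step 2**
Reactants: 2 2-nitrophenylglyoxal; 3 indole (2.1 equiv)
Product: 5 2,2-di(1H-indol-3-yl)-1-(2-nitrophenyl)ethanone, via mono-indolyl carbinol 4 (not isolated)
Conditions: p-TsOH·H2O (10 mol %), MeCN, rt
Reagents that add atoms: none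
Why: Acid-catalysed double Friedel–Crafts reaction (bis-indolylation of an arylglyoxal), in which indole C3 adds to the aldehyde carbon, by far the more electrophilic and less hindered carbonyl, to give racemic carbinol 4, which ionises to an indole-stabilised azafulvenium ion that takes up the second indole at C3, so that the stereocentre of 4 is erased and none remains.

**Step 3**
Reactants: 5 2,2-di(1H-indol-3-yl)-1-(2-nitrophenyl)ethanone
Product: 6 1-(2-aminophenyl)-2,2-di(1H-indol-3-yl)ethanone
Conditions: H2 (1 atm), Pd/C (10 wt %), EtOAc/EtOH, rt; filtration under N2, used without storage
Reagents that add atoms: none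
Why: Catalytic hydrogenation of a nitroarene to the aniline under neutral conditions, which should leave the hindered aryl ketone, the indoles and the acid-sensitive bis(indolyl)methine untouched, and the new amine cannot condense with its own ketone because that would need a four-membered ring.

**Step 4**
Reactants: 6 1-(2-aminophenyl)-2,2-di(1H-indol-3-yl)ethanone
Product: 9 2,2-bis(3'-indolyl)indoxyl [2,2-di(1H-indol-3-yl)indolin-3-one], via alpha-iodo ketone 7 (not isolated), via alkylideneindolenine 8 (not isolated)
Conditions: undivided cell, graphite anode, Pt cathode, constant current (about 5 mA cm-2, 2.2–2.5 F mol-1), nBu4NI (20 mol %), nBu4NBF4 (0.1 M), MeCN/MeOH 4:1, N2, rt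
Reagents that add atoms: none
Why: Proposed new method: iodide is oxidised at the anode to iodine at a potential well below those of the indole rings and of the aminoaryl ketone, methoxide formed at the cathode (with H2) enolises the only enolisable C–H of 6, iodine converts the enolate into the tertiary alpha-iodo ketone 7, and the lone pair of an indole nitrogen expels iodide at once (with loss of that N–H proton) to give the 3-alkylidene-3H-indole 8. The ortho NH2 group then adds to the exocyclic carbon of 8, which restores the indole, forms the N1–C2 bond and completes the fully substituted carbon, so that the net event is a dehydrogenative C(sp3)–H/N–H coupling in which current replaces the chemical oxidant. The closest known reaction types are the iodide-mediated anodic alpha-C–H amination of ketones, the two-electron oxidation of bis(indolyl)methanes to azafulvenium ions by quinones such as DDQ, and the conjugate addition of nitrogen nucleophiles to 3-alkylideneindolenines; new is their union in a ring closure on an unprotected bis(indolyl)methine that ends in a C2-quaternary indoxyl. The five-membered ring closes in the 5-exo-trig mode (the C=C bond that is consumed lies outside the new ring, and the crowded tetrasubstituted alkene twists the aroyl group so that NH2 lies over its face), and no stereocentre arises because C2 bears two identical indol-3-yl groups. The step needs site selectivity for one C–H bond over three N–H groups, two free indole C2 positions and the activated aminophenyl ring, and for N1 over methanol as nucleophile: the methine is the only acidic C–H and the only site whose cation is carried by two indoles, only the aniline nitrogen reaches it through a five-membered transition state, and capture by methanol or iodide is reversible whereas the closure is not. The product has no hydrogen left at C2 and therefore cannot re-enter the mediated cycle, which guards it against over-oxidation.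

**Compound list**

1 | 2'-nitroacetophenone | CC(=O)c1ccccc1[N+](=O)[O-] | starting material
2 | 2-nitrophenylglyoxal | O=CC(=O)c1ccccc1[N+](=O)[O-] | intermediate
3 | indole | c1ccc2[nH]ccc2c1 | starting material
4 | 2-hydroxy-2-(1H-indol-3-yl)-1-(2-nitrophenyl)ethanone (racemic, not isolated) | O=C(c1ccccc1[N+](=O)[O-])C(O)c1c[nH]c2ccccc12 | intermediate
5 | 2,2-di(1H-indol-3-yl)-1-(2-nitrophenyl)ethanone | O=C(c1ccccc1[N+](=O)[O-])C(c1c[nH]c2ccccc12)c1c[nH]c2ccccc12 | intermediate
6 | 1-(2-aminophenyl)-2,2-di(1H-indol-3-yl)ethanone | Nc1ccccc1C(=O)C(c1c[nH]c2ccccc12)c1c[nH]c2ccccc12 | intermediate
7 | 1-(2-aminophenyl)-2-iodo-2,2-di(1H-indol-3-yl)ethanone (not isolated) | Nc1ccccc1C(=O)C(I)(c1c[nH]c2ccccc12)c1c[nH]c2ccccc12 | intermediate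
8 | 1-(2-aminophenyl)-2-(1H-indol-3-yl)-2-(3H-indol-3-ylidene)ethanone (alkene geometry open, both forms close to the same product, not isolated) | Nc1ccccc1C(=O)C(c1c[nH]c2ccccc12)=C1C=Nc2ccccc12 | intermediate
9 | 2,2-bis(3'-indolyl)indoxyl (achiral) | O=C1c2ccccc2NC1(c1c[nH]c2ccccc12)c1c[nH]c2ccccc12 | target

**Total step count:** 4. **Longest linear sequence:** 4 steps (1 → 2 → 5 → 6 → 9).

**Steps most likely to fail**

**Step 4.** Oxidation may go to the wrong site. Possible courses are iodination of the aminophenyl ring or of an indole C2 position, direct electron transfer from the indoles with oligomer films on the anode, or enolisation too slow at the crowded methine.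

The fallback gives up C–H oxidation. It closes the same N1–C2 bond by condensation at a carbon that already has the ketone oxidation level, and sets the quaternary centre afterwards by a C–C bond, using known reaction types throughout. It sets out from 2 and comes back to the route at 9.
- With one equivalent of 3 and no acid (EtOH/H2O, rt) the addition should stop at carbinol 4, which is isolated this time.
- MnO2 (CH2Cl2, rt) should oxidise 4 to 1-(1H-indol-3-yl)-2-(2-nitrophenyl)ethane-1,2-dione F1.
- Hydrogenation (H2, Pd/C, EtOAc) gives 1-(2-aminophenyl)-2-(1H-indol-3-yl)ethane-1,2-dione F2.
- F2 cyclodehydrates under catalytic p-TsOH to the cyclic ketimine 2-(1H-indol-3-yl)-3H-indol-3-one F3.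
- Aza-Friedel–Crafts addition of a second equivalent of 3 to the C=N bond of F3 in the same pot gives 9.

**Step 3.** The half-reduced nitrogen (hydroxylamine stage) may be captured by the neighbouring ketone or by the enolisable methine before reduction is complete. The amine may also oxidise in air during isolation.

The fallback makes this capture the plan and reduces in two separate stages through a stable heterocycle that masks both ketone and nitrogen. It sets out from 5 and comes back at 6.
- SnCl2·2H2O (EtOAc/EtOH, rt to 50 °C) should give, by reductive heterocyclisation of the 2-nitroaryl ketone, 3-[di(1H-indol-3-yl)methyl]-2,1-benzisoxazole F4.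
- Reductive N–O cleavage of F4 (Fe powder, AcOH/EtOH/H2O, 60 °C) opens the ring to 6.

**Step 2.** The reaction may stop at the mono-adduct, because ionisation of a carbinol next to an electron-poor aroyl group is slow. The isolated keto aldehyde may oligomerise or hydrate, and indole may dimerise under acid.

The fallback is an iodine/DMSO domino dual heteroarylation of the methyl ketone, which also makes step 1 unnecessary. It sets out from 1 (with 3) and comes back at 5.
- I2 (1.1 equiv) in DMSO at 100 °C converts 1 into 2-iodo-1-(2-nitrophenyl)ethanone F5.
- Kornblum oxidation of F5 by DMSO releases 2 slowly in the presence of 3.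
- The iodine and acid present at this temperature drive both Friedel–Crafts events through 4 to 5.

**Further compounds**

F1 | step 4 | 1-(1H-indol-3-yl)-2-(2-nitrophenyl)ethane-1,2-dione | O=C(C(=O)c1c[nH]c2ccccc12)c1ccccc1[N+](=O)[O-]
F2 | step 4 | 1-(2-aminophenyl)-2-(1H-indol-3-yl)ethane-1,2-dione | Nc1ccccc1C(=O)C(=O)c1c[nH]c2ccccc12
F3 | step 4 | 2-(1H-indol-3-yl)-3H-indol-3-one | O=C1C(c2c[nH]c3ccccc23)=Nc2ccccc12
F4 | step 3 | 3-[di(1H-indol-3-yl)methyl]-2,1-benzisoxazole | C(c1c[nH]c2ccccc12)(c1c[nH]c2ccccc12)c1onc2ccccc12
F5 | step 2 | 2-iodo-1-(2-nitrophenyl)ethanone | O=C(CI)c1ccccc1[N+](=O)[O-]
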